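**Assumption:** the target is taken exactly as the given SMILES, i.e. (6S,7R,10S,11R) in the chain numbering below, with both trisubstituted olefins Z.

Chain numbering used in the text: HOC1H2–C2H=C3(Me)–C4H2–C5H2–C6H(O)–C7(Me)(O)–C8H2–C9H2–C10H(OH)–C11–C12H2–C13H2–C14H=C15(Me)–C16H2OH; C17 is the lactone carbonyl on C11. Abbreviations: TBDPS = tert-butyldiphenylsilyl, PMB = 4-methoxybenzyl, TES = triethylsilyl.

## Retrosynthetic overview

1. The lactone bridge C7–O–C17(=O) is closed last, by oxidative lactonisation across a 2,6-cis oxepane; desilylation then frees the three hydroxyls.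
2. The C12–C16 arm comes from an allyl group on C11 (hydroboration, oxidation, Still–Gennari olefination); quaternary C11 comes from Fráter–Seebach allylation of a β-hydroxy ester.
3. The oxepane is the first ring formed, by ring-closing metathesis at C8=C9 followed by hydroxyl-directed hydrogenation.
4. The key C10–C11 bond is made by an intermolecular Evans glycolate aldol between the glycolyl imide of the C1–C8 fragment and acrolein; this sets C10.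
5. The C1–C8 fragment with its C6/C7 oxygens comes from nerol by allylic oxidation, Sharpless epoxidation and Payne rearrangement with ylide homologation.

## Route

Step 1
Reactants: 1 nerol
Product: 2 (2Z)-1-(TBDPS-oxy)-3,7-dimethylocta-2,6-diene
Conditions: TBDPSCl, imidazole, DMF, 0 °C to rt
Reagents that add atoms: tert-butyl(chloro)diphenylsilane CC(C)(C)[Si](Cl)(c1ccccc1)c1ccccc1
Why: Imidazole-promoted silyl ether formation protects the primary allylic alcohol without touching the Z olefin.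

Step 2
Reactants: 2
Product: 3 (2E,6Z)-8-(TBDPS-oxy)-2,6-dimethylocta-2,6-dien-1-ol
Conditions: SeO2 (0.2 equiv), t-BuOOH, salicylic acid (cat.), CH2Cl2, 0 °C to rt
Reagents that add atoms: selenium dioxide O=[Se]=O (catalytic oxygen carrier); tert-butyl hydroperoxide CC(C)(C)OO (terminal oxygen source)
Why: Riley allylic oxidation (ene reaction then [2,3]-shift) attacks the electron-rich terminal olefin at its E methyl group, while the C2=C3 olefin is deactivated by the allylic silyl ether.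

Step 3
Reactants: 3
Product: 4 [(2S,3S)-3-[(3Z)-5-(TBDPS-oxy)-3-methylpent-3-en-1-yl]-2-methyloxiran-2-yl]methanol
Conditions: Ti(OiPr)4 (10 mol%), L-(+)-diethyl tartrate (12 mol%), t-BuOOH, 4 Å MS, CH2Cl2, −20 °C
Reagents that add atoms: tert-butyl hydroperoxide CC(C)(C)OO
Why: Sharpless asymmetric epoxidation acts only on the free allylic alcohol, and L-(+)-tartrate gives the (6S,7S)-epoxide as for other E-2-methyl allylic alcohols.

Step 4
Reactants: 4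
Product: 6 (3R,4S,7Z)-9-(TBDPS-oxy)-3,7-dimethylnona-1,7-diene-3,4-diol, via Payne-rearranged terminal epoxide 5 (not isolated)
Conditions: Me3S+ I− (5 equiv), n-BuLi (4.8 equiv), THF, −10 °C to rt
Reagents that add atoms: trimethylsulfonium iodide C[S+](C)C.[I-]
Why: Payne rearrangement (the C8 alkoxide opens the epoxide at C7 with inversion, C6 retained) is followed by Corey–Chaykovsky-type ylide opening of the terminal epoxide and loss of Me2S, giving the one-carbon-homologated tertiary allylic alcohol with 6S,7R.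

Step 5
Reactants: 6
Product: 7 (4R,5S)-5-[(3Z)-5-(TBDPS-oxy)-3-methylpent-3-en-1-yl]-4-ethenyl-2-(4-methoxyphenyl)-4-methyl-1,3-dioxolane (both acetal epimers)
Conditions: 4-MeOC6H4CH(OMe)2, PPTS (cat.), CH2Cl2, rt
Reagents that add atoms: 4-methoxybenzaldehyde dimethyl acetal COc1ccc(cc1)C(OC)OC
Why: Acid-catalysed transacetalisation ties the 1,2-diol into a dioxolane; the new acetal centre is inconsequential.

Step 6
Reactants: 7
Product: 8 (3R,4S,7Z)-9-(TBDPS-oxy)-3-(PMB-oxy)-3,7-dimethylnona-1,7-dien-4-ol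
Conditions: iBu2AlH (3 equiv), CH2Cl2, −78 to 0 °C
Reagents that add atoms: none
Why: Regioselective reductive acetal opening: aluminium binds the less hindered O6, that C–O bond breaks and hydride reduces the oxocarbenium on O7, leaving a tertiary PMB ether and the free C6 alcohol.

Step 7
Reactants: 8; 9 bromoacetic acid
Product: 10 {[(3R,4S,7Z)-9-(TBDPS-oxy)-3-(PMB-oxy)-3,7-dimethylnona-1,7-dien-4-yl]oxy}acetic acid
Conditions: NaH (3 equiv), THF/DMF, 0 °C to rt; then 1 M HCl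
Reagents that add atoms: none
Why: Williamson etherification of the secondary alkoxide with sodium bromoacetate installs C11 and C17 without touching the C6–O bond, so C6 keeps its configuration.

Step 8
Reactants: 10; 11 (4R)-4-benzyl-1,3-oxazolidin-2-one
Product: 13 (4R)-4-benzyl-3-({[(3R,4S,7Z)-9-(TBDPS-oxy)-3-(PMB-oxy)-3,7-dimethylnona-1,7-dien-4-yl]oxy}acetyl)-1,3-oxazolidin-2-one, via mixed pivalic anhydride 12 (not isolated)
Conditions: t-BuCOCl, Et3N, THF, −78 to 0 °C; then lithiated 11 (n-BuLi, THF, −78 °C), −78 to 0 °C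
Reagents that add atoms: none
Why: N-acylation of the lithiated oxazolidinone by the mixed anhydride occurs at the unhindered glycolyl carbonyl and gives the glycolate imide.

Step 9
Reactants: 13; 14 acrolein
Product: 16 (4R)-4-benzyl-3-[(2R,3S)-3-hydroxy-2-{[(3R,4S,7Z)-9-(TBDPS-oxy)-3-(PMB-oxy)-3,7-dimethylnona-1,7-dien-4-yl]oxy}pent-4-enoyl]-1,3-oxazolidin-2-one, via dibutylboron Z-enolate 15 (not isolated)
Conditions: Bu2BOTf, Et3N, CH2Cl2, −78 to 0 °C; 14, −78 to 0 °C; H2O2, MeOH, pH 7 buffer, 0 °C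
Reagents that add atoms: none
Why: Intermolecular Evans syn glycolate aldol: the Z-boron enolate adds 1,2 to acrolein through a Zimmerman–Traxler chair, and the (R)-benzyl auxiliary directs attack to give 10S (and provisional 11R), forming the C10–C11 bond.

Step 10
Reactants: 16
Product: 17 methyl (2R,3S)-3-hydroxy-2-{[(3R,4S,7Z)-9-(TBDPS-oxy)-3-(PMB-oxy)-3,7-dimethylnona-1,7-dien-4-yl]oxy}pent-4-enoate
Conditions: MeMgBr, MeOH, CH2Cl2, 0 °C
Reagents that add atoms: methanol CO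
Why: Transesterification by MeOMgBr cleaves the exocyclic imide acyl group without retro-aldol and releases the auxiliary.

Step 11
Reactants: 17
Product: 18 methyl (2R,3S,6R,7S)-7-[(3Z)-5-(TBDPS-oxy)-3-methylpent-3-en-1-yl]-3-hydroxy-6-(PMB-oxy)-6-methyl-2,3,6,7-tetrahydrooxepine-2-carboxylate
Conditions: second-generation Grubbs catalyst RuCl2(=CHPh)(PCy3)(H2IMes) (5 mol%), CH2Cl2 (2 mM), 40 °C
Reagents that add atoms: none
Why: Ring-closing metathesis of the two vinyl groups (initiation at the unhindered C9 vinyl) forms the seven-membered ether at C8=C9 with loss of ethene, while the trisubstituted C2=C3 olefin is inert.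

Step 12
Reactants: 18
Product: 19 methyl (2R,3S,6R,7S)-7-[(3Z)-5-(TBDPS-oxy)-3-methylpent-3-en-1-yl]-3-hydroxy-6-(PMB-oxy)-6-methyloxepane-2-carboxylate
Conditions: [Rh(nbd)(dppb)]BF4 (5 mol%), H2 (50 atm), CH2Cl2, rt
Reagents that add atoms: none
Why: Hydroxyl-directed homogeneous hydrogenation: the cationic rhodium catalyst binds the C10 hydroxyl and reduces only the adjacent ring olefin, leaving the undirected trisubstituted olefin.

Step 13
Reactants: 19; 20 allyl bromide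
Product: 22 methyl (2R,3S,6R,7S)-7-[(3Z)-5-(TBDPS-oxy)-3-methylpent-3-en-1-yl]-3-hydroxy-6-(PMB-oxy)-6-methyl-2-(prop-2-en-1-yl)oxepane-2-carboxylate, via dilithium alkoxide-enolate 21 (not isolated)
Conditions: LiN(iPr)2 (2.4 equiv), THF, −78 to −30 °C; 20, DMPU, −78 to −20 °C
Reagents that add atoms: none
Why: Fráter–Seebach alkylation: in the lithium-chelated alkoxide–enolate the allyl bromide enters anti to ring carbon C9 (trans to the C10 oxygen), so the allyl group takes the place of H and quaternary C11 is set as R; the β-alkoxide cannot be eliminated.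

Step 14
Reactants: 22
Product: 23 methyl (2R,3S,6R,7S)-7-[(3Z)-5-(TBDPS-oxy)-3-methylpent-3-en-1-yl]-6-(PMB-oxy)-6-methyl-2-(prop-2-en-1-yl)-3-(TES-oxy)oxepane-2-carboxylate
Conditions: Et3SiOTf, 2,6-lutidine, CH2Cl2, −78 °C
Reagents that add atoms: triethylsilyl trifluoromethanesulfonate CC[Si](CC)(CC)OS(=O)(=O)C(F)(F)F
Why: Silyl triflate silylation caps the hindered C10 hydroxyl so that later basic and oxidative steps cannot cause retro-aldol or over-oxidation.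

Step 15
Reactants: 23
Product: 25 methyl (2R,3S,6R,7S)-7-[(3Z)-5-(TBDPS-oxy)-3-methylpent-3-en-1-yl]-2-(3-hydroxypropyl)-6-(PMB-oxy)-6-methyl-3-(TES-oxy)oxepane-2-carboxylate, via B-alkyl-9-BBN borane 24 (not isolated)
Conditions: 9-BBN, THF, 0 °C to rt; then NaOH, H2O2, 0 °C
Reagents that add atoms: hydrogen peroxide OO
Why: Anti-Markovnikov hydroboration–oxidation: 9-BBN reacts only with the monosubstituted terminal olefin, and the hindered ester survives the brief alkaline peroxide work-up.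

Step 16
Reactants: 25
Product: 26 methyl (2R,3S,6R,7S)-7-[(3Z)-5-(TBDPS-oxy)-3-methylpent-3-en-1-yl]-6-(PMB-oxy)-6-methyl-2-(3-oxopropyl)-3-(TES-oxy)oxepane-2-carboxylate
Conditions: Dess–Martin periodinane, CH2Cl2, rt
Reagents that add atoms: none
Why: Dess–Martin oxidation converts the primary alcohol to the C14 aldehyde under neutral conditions.

Step 17
Reactants: 26; 27 ethyl 2-[bis(2,2,2-trifluoroethoxy)phosphoryl]propanoate
Product: 28 methyl (2R,3S,6R,7S)-2-[(3Z)-5-ethoxy-4-methyl-5-oxopent-3-en-1-yl]-7-[(3Z)-5-(TBDPS-oxy)-3-methylpent-3-en-1-yl]-6-(PMB-oxy)-6-methyl-3-(TES-oxy)oxepane-2-carboxylate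
Conditions: KN(SiMe3)2, 18-crown-6, THF, −78 °C
Reagents that add atoms: none
Why: Still–Gennari olefination (Z-selective Horner–Wadsworth–Emmons) gives the trisubstituted enoate with the chain cis to the ester, which is the geometry of the C14=C15 olefin.

Step 18
Reactants: 28
Product: 29 (2Z)-5-[(2S,3S,6R,7S)-7-[(3Z)-5-(TBDPS-oxy)-3-methylpent-3-en-1-yl]-2-(hydroxymethyl)-6-(PMB-oxy)-6-methyl-3-(TES-oxy)oxepan-2-yl]-2-methylpent-2-en-1-ol
Conditions: iBu2AlH (6 equiv), CH2Cl2, −78 to 0 °C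
Reagents that add atoms: none
Why: Exhaustive hydride reduction takes the enoate 1,2 to the Z-allylic alcohol and the hindered C17 ester to the neopentyl alcohol, avoiding any need to differentiate the two esters (the C11 descriptor changes letter only through priorities).

Step 19
Reactants: 29
Product: 30 [(2S,3S,6R,7S)-2-[(3Z)-5-(TBDPS-oxy)-4-methylpent-3-en-1-yl]-7-[(3Z)-5-(TBDPS-oxy)-3-methylpent-3-en-1-yl]-6-(PMB-oxy)-6-methyl-3-(TES-oxy)oxepan-2-yl]methanol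
Conditions: TBDPSCl (1.05 equiv), imidazole, CH2Cl2, 0 °C
Reagents that add atoms: tert-butyl(chloro)diphenylsilane CC(C)(C)[Si](Cl)(c1ccccc1)c1ccccc1
Why: Sterically controlled silylation takes the unhindered allylic C16 hydroxyl and leaves the neopentyl C17 hydroxyl beside the quaternary centre.

Step 20
Reactants: 30
Product: 31 [(2S,3S,6R,7S)-2-[(3Z)-5-(TBDPS-oxy)-4-methylpent-3-en-1-yl]-7-[(3Z)-5-(TBDPS-oxy)-3-methylpent-3-en-1-yl]-6-hydroxy-6-methyl-3-(TES-oxy)oxepan-2-yl]methanol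
Conditions: DDQ, CH2Cl2/pH 7 buffer, 0 °C
Reagents that add atoms: none
Why: Oxidative PMB ether cleavage frees the tertiary C7 hydroxyl without affecting silyl ethers or olefins.

Step 21
Reactants: 31
Product: 34 (1R,2S,5R,9S)-1-[(3Z)-5-(TBDPS-oxy)-4-methylpent-3-en-1-yl]-9-[(3Z)-5-(TBDPS-oxy)-3-methylpent-3-en-1-yl]-5-methyl-2-(TES-oxy)-6,8-dioxabicyclo[3.2.2]nonan-7-one, via hydroxy aldehyde 32 (not isolated), via bridged lactol 33 (not isolated)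
Conditions: (n-Pr4N)RuO4 (10 mol%), N-methylmorpholine N-oxide, 4 Å MS, CH2Cl2, rt
Reagents that add atoms: none
Why: Ley–Griffith oxidative lactonisation: the primary alcohol is oxidised to the aldehyde, the cis tertiary C7 hydroxyl adds to give the bridged lactol, and this is oxidised to the lactone; all four stereocentres are already in place and the tertiary alcohol cannot be oxidised.

Step 22
Reactants: 34
Product: 35 (1R,2S,5R,9S)-2-hydroxy-1-[(3Z)-5-hydroxy-4-methylpent-3-en-1-yl]-9-[(3Z)-5-hydroxy-3-methylpent-3-en-1-yl]-5-methyl-6,8-dioxabicyclo[3.2.2]nonan-7-one (CNP0105745.1)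
Conditions: Bu4NF, AcOH, THF, rt
Reagents that add atoms: none
Why: Acetic acid-buffered fluoride desilylation removes the TES and both TBDPS groups without retro-aldol of the β-hydroxy lactone.

## Compound list

1 | nerol, (2Z)-3,7-dimethylocta-2,6-dien-1-ol | CC(C)=CCC/C(C)=C\CO | starting material
2 | (2Z)-1-(TBDPS-oxy)-3,7-dimethylocta-2,6-diene | CC(C)=CCC/C(C)=C\CO[Si](c1ccccc1)(c1ccccc1)C(C)(C)C | intermediate
3 | (2E,6Z)-8-(TBDPS-oxy)-2,6-dimethylocta-2,6-dien-1-ol | OC/C(C)=C/CC/C(C)=C\CO[Si](c1ccccc1)(c1ccccc1)C(C)(C)C | intermediate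
4 | [(2S,3S)-3-[(3Z)-5-(TBDPS-oxy)-3-methylpent-3-en-1-yl]-2-methyloxiran-2-yl]methanol | OC[C@]1(C)O[C@H]1CC/C(C)=C\CO[Si](c1ccccc1)(c1ccccc1)C(C)(C)C | intermediate
5 | (1S,4Z)-6-(TBDPS-oxy)-4-methyl-1-[(2R)-2-methyloxiran-2-yl]hex-4-en-1-ol (not isolated) | C[C@@]1(CO1)[C@@H](O)CC/C(C)=C\CO[Si](c1ccccc1)(c1ccccc1)C(C)(C)C | intermediate
6 | (3R,4S,7Z)-9-(TBDPS-oxy)-3,7-dimethylnona-1,7-diene-3,4-diol | C=C[C@@](C)(O)[C@@H](O)CC/C(C)=C\CO[Si](c1ccccc1)(c1ccccc1)C(C)(C)C | intermediate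
7 | (4R,5S)-5-[(3Z)-5-(TBDPS-oxy)-3-methylpent-3-en-1-yl]-4-ethenyl-2-(4-methoxyphenyl)-4-methyl-1,3-dioxolane, both acetal epimers | C=C[C@@]1(C)OC(c2ccc(OC)cc2)O[C@H]1CC/C(C)=C\CO[Si](c1ccccc1)(c1ccccc1)C(C)(C)C | intermediate
8 | (3R,4S,7Z)-9-(TBDPS-oxy)-3-(PMB-oxy)-3,7-dimethylnona-1,7-dien-4-ol | C=C[C@@](C)(OCc1ccc(OC)cc1)[C@@H](O)CC/C(C)=C\CO[Si](c1ccccc1)(c1ccccc1)C(C)(C)C | intermediate
9 | bromoacetic acid | OC(=O)CBr | starting material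
10 | {[(3R,4S,7Z)-9-(TBDPS-oxy)-3-(PMB-oxy)-3,7-dimethylnona-1,7-dien-4-yl]oxy}acetic acid | C=C[C@@](C)(OCc1ccc(OC)cc1)[C@@H](OCC(O)=O)CC/C(C)=C\CO[Si](c1ccccc1)(c1ccccc1)C(C)(C)C | intermediate
11 | (4R)-4-benzyl-1,3-oxazolidin-2-one | O=C1N[C@H](Cc2ccccc2)CO1 | starting material
12 | mixed anhydride of 10 with pivalic acid (not isolated) | C=C[C@@](C)(OCc1ccc(OC)cc1)[C@@H](OCC(=O)OC(=O)C(C)(C)C)CC/C(C)=C\CO[Si](c1ccccc1)(c1ccccc1)C(C)(C)C | intermediate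
13 | (4R)-4-benzyl-3-({[(3R,4S,7Z)-9-(TBDPS-oxy)-3-(PMB-oxy)-3,7-dimethylnona-1,7-dien-4-yl]oxy}acetyl)-1,3-oxazolidin-2-one | C=C[C@@](C)(OCc1ccc(OC)cc1)[C@@H](OCC(=O)N1[C@H](Cc2ccccc2)COC1=O)CC/C(C)=C\CO[Si](c1ccccc1)(c1ccccc1)C(C)(C)C | intermediate
14 | acrolein | C=CC=O | starting material
15 | dibutylboron (Z)-enolate of 13 (not isolated) | C=C[C@@](C)(OCc1ccc(OC)cc1)[C@@H](O/C=C(\OB(CCCC)CCCC)N1[C@H](Cc2ccccc2)COC1=O)CC/C(C)=C\CO[Si](c1ccccc1)(c1ccccc1)C(C)(C)C | intermediate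
16 | (4R)-4-benzyl-3-[(2R,3S)-3-hydroxy-2-{[(3R,4S,7Z)-9-(TBDPS-oxy)-3-(PMB-oxy)-3,7-dimethylnona-1,7-dien-4-yl]oxy}pent-4-enoyl]-1,3-oxazolidin-2-one | C=C[C@@](C)(OCc1ccc(OC)cc1)[C@@H](O[C@H]([C@@H](O)C=C)C(=O)N1[C@H](Cc2ccccc2)COC1=O)CC/C(C)=C\CO[Si](c1ccccc1)(c1ccccc1)C(C)(C)C | intermediate
17 | methyl (2R,3S)-3-hydroxy-2-{[(3R,4S,7Z)-9-(TBDPS-oxy)-3-(PMB-oxy)-3,7-dimethylnona-1,7-dien-4-yl]oxy}pent-4-enoate | C=C[C@@](C)(OCc1ccc(OC)cc1)[C@@H](O[C@H]([C@@H](O)C=C)C(=O)OC)CC/C(C)=C\CO[Si](c1ccccc1)(c1ccccc1)C(C)(C)C | intermediate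
18 | methyl (2R,3S,6R,7S)-7-[(3Z)-5-(TBDPS-oxy)-3-methylpent-3-en-1-yl]-3-hydroxy-6-(PMB-oxy)-6-methyl-2,3,6,7-tetrahydrooxepine-2-carboxylate | COC(=O)[C@@H]1O[C@@H](CC/C(C)=C\CO[Si](c2ccccc2)(c2ccccc2)C(C)(C)C)[C@](C)(OCc2ccc(OC)cc2)C=C[C@@H]1O | intermediate
19 | methyl (2R,3S,6R,7S)-7-[(3Z)-5-(TBDPS-oxy)-3-methylpent-3-en-1-yl]-3-hydroxy-6-(PMB-oxy)-6-methyloxepane-2-carboxylate | COC(=O)[C@@H]1O[C@@H](CC/C(C)=C\CO[Si](c2ccccc2)(c2ccccc2)C(C)(C)C)[C@](C)(OCc2ccc(OC)cc2)CC[C@@H]1O | intermediate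
20 | allyl bromide | C=CCBr | starting material
21 | dilithium alkoxide-enolate of 19, enolate oxygen cis to C10 (not isolated) | [Li+].[Li+].[O-]/C(OC)=C1/O[C@@H](CC/C(C)=C\CO[Si](c2ccccc2)(c2ccccc2)C(C)(C)C)[C@](C)(OCc2ccc(OC)cc2)CC[C@@H]1[O-] | intermediate
22 | methyl (2R,3S,6R,7S)-7-[(3Z)-5-(TBDPS-oxy)-3-methylpent-3-en-1-yl]-3-hydroxy-6-(PMB-oxy)-6-methyl-2-(prop-2-en-1-yl)oxepane-2-carboxylate | COC(=O)[C@]1(CC=C)O[C@@H](CC/C(C)=C\CO[Si](c2ccccc2)(c2ccccc2)C(C)(C)C)[C@](C)(OCc2ccc(OC)cc2)CC[C@@H]1O | intermediate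
23 | methyl (2R,3S,6R,7S)-7-[(3Z)-5-(TBDPS-oxy)-3-methylpent-3-en-1-yl]-6-(PMB-oxy)-6-methyl-2-(prop-2-en-1-yl)-3-(TES-oxy)oxepane-2-carboxylate | COC(=O)[C@]1(CC=C)O[C@@H](CC/C(C)=C\CO[Si](c2ccccc2)(c2ccccc2)C(C)(C)C)[C@](C)(OCc2ccc(OC)cc2)CC[C@@H]1O[Si](CC)(CC)CC | intermediate
24 | 9-BBN adduct of 23, boron on the terminal carbon of the former allyl group (not isolated) | COC(=O)[C@]1(CCCB2C3CCCC2CCC3)O[C@@H](CC/C(C)=C\CO[Si](c2ccccc2)(c2ccccc2)C(C)(C)C)[C@](C)(OCc2ccc(OC)cc2)CC[C@@H]1O[Si](CC)(CC)CC | intermediate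
25 | methyl (2R,3S,6R,7S)-7-[(3Z)-5-(TBDPS-oxy)-3-methylpent-3-en-1-yl]-2-(3-hydroxypropyl)-6-(PMB-oxy)-6-methyl-3-(TES-oxy)oxepane-2-carboxylate | COC(=O)[C@]1(CCCO)O[C@@H](CC/C(C)=C\CO[Si](c2ccccc2)(c2ccccc2)C(C)(C)C)[C@](C)(OCc2ccc(OC)cc2)CC[C@@H]1O[Si](CC)(CC)CC | intermediate
26 | methyl (2R,3S,6R,7S)-7-[(3Z)-5-(TBDPS-oxy)-3-methylpent-3-en-1-yl]-6-(PMB-oxy)-6-methyl-2-(3-oxopropyl)-3-(TES-oxy)oxepane-2-carboxylate | COC(=O)[C@]1(CCC=O)O[C@@H](CC/C(C)=C\CO[Si](c2ccccc2)(c2ccccc2)C(C)(C)C)[C@](C)(OCc2ccc(OC)cc2)CC[C@@H]1O[Si](CC)(CC)CC | intermediate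
27 | ethyl 2-[bis(2,2,2-trifluoroethoxy)phosphoryl]propanoate | CCOC(=O)C(C)P(=O)(OCC(F)(F)F)OCC(F)(F)F | starting material
28 | methyl (2R,3S,6R,7S)-2-[(3Z)-5-ethoxy-4-methyl-5-oxopent-3-en-1-yl]-7-[(3Z)-5-(TBDPS-oxy)-3-methylpent-3-en-1-yl]-6-(PMB-oxy)-6-methyl-3-(TES-oxy)oxepane-2-carboxylate | COC(=O)[C@]1(CC/C=C(/C)C(=O)OCC)O[C@@H](CC/C(C)=C\CO[Si](c2ccccc2)(c2ccccc2)C(C)(C)C)[C@](C)(OCc2ccc(OC)cc2)CC[C@@H]1O[Si](CC)(CC)CC | intermediate
29 | (2Z)-5-[(2S,3S,6R,7S)-7-[(3Z)-5-(TBDPS-oxy)-3-methylpent-3-en-1-yl]-2-(hydroxymethyl)-6-(PMB-oxy)-6-methyl-3-(TES-oxy)oxepan-2-yl]-2-methylpent-2-en-1-ol | OC[C@]1(CC/C=C(/C)CO)O[C@@H](CC/C(C)=C\CO[Si](c2ccccc2)(c2ccccc2)C(C)(C)C)[C@](C)(OCc2ccc(OC)cc2)CC[C@@H]1O[Si](CC)(CC)CC | intermediate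
30 | [(2S,3S,6R,7S)-2-[(3Z)-5-(TBDPS-oxy)-4-methylpent-3-en-1-yl]-7-[(3Z)-5-(TBDPS-oxy)-3-methylpent-3-en-1-yl]-6-(PMB-oxy)-6-methyl-3-(TES-oxy)oxepan-2-yl]methanol | OC[C@]1(CC/C=C(/C)CO[Si](c2ccccc2)(c2ccccc2)C(C)(C)C)O[C@@H](CC/C(C)=C\CO[Si](c2ccccc2)(c2ccccc2)C(C)(C)C)[C@](C)(OCc2ccc(OC)cc2)CC[C@@H]1O[Si](CC)(CC)CC | intermediate
31 | [(2S,3S,6R,7S)-2-[(3Z)-5-(TBDPS-oxy)-4-methylpent-3-en-1-yl]-7-[(3Z)-5-(TBDPS-oxy)-3-methylpent-3-en-1-yl]-6-hydroxy-6-methyl-3-(TES-oxy)oxepan-2-yl]methanol | OC[C@]1(CC/C=C(/C)CO[Si](c2ccccc2)(c2ccccc2)C(C)(C)C)O[C@@H](CC/C(C)=C\CO[Si](c2ccccc2)(c2ccccc2)C(C)(C)C)[C@](C)(O)CC[C@@H]1O[Si](CC)(CC)CC | intermediate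
32 | (2R,3S,6R,7S)-2-[(3Z)-5-(TBDPS-oxy)-4-methylpent-3-en-1-yl]-7-[(3Z)-5-(TBDPS-oxy)-3-methylpent-3-en-1-yl]-6-hydroxy-6-methyl-3-(TES-oxy)oxepane-2-carbaldehyde (not isolated) | O=C[C@]1(CC/C=C(/C)CO[Si](c2ccccc2)(c2ccccc2)C(C)(C)C)O[C@@H](CC/C(C)=C\CO[Si](c2ccccc2)(c2ccccc2)C(C)(C)C)[C@](C)(O)CC[C@@H]1O[Si](CC)(CC)CC | intermediate
33 | (1R,2S,5R,9S)-1-[(3Z)-5-(TBDPS-oxy)-4-methylpent-3-en-1-yl]-9-[(3Z)-5-(TBDPS-oxy)-3-methylpent-3-en-1-yl]-5-methyl-2-(TES-oxy)-6,8-dioxabicyclo[3.2.2]nonan-7-ol, lactol epimers (not isolated) | C/C(=C/CC[C@@]12O[C@@H](CC/C(C)=C\CO[Si](c3ccccc3)(c3ccccc3)C(C)(C)C)[C@@](C)(CC[C@@H]1O[Si](CC)(CC)CC)OC2O)CO[Si](c1ccccc1)(c1ccccc1)C(C)(C)C | intermediate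
34 | (1R,2S,5R,9S)-1-[(3Z)-5-(TBDPS-oxy)-4-methylpent-3-en-1-yl]-9-[(3Z)-5-(TBDPS-oxy)-3-methylpent-3-en-1-yl]-5-methyl-2-(TES-oxy)-6,8-dioxabicyclo[3.2.2]nonan-7-one | C/C(=C/CC[C@@]12O[C@@H](CC/C(C)=C\CO[Si](c3ccccc3)(c3ccccc3)C(C)(C)C)[C@@](C)(CC[C@@H]1O[Si](CC)(CC)CC)OC2=O)CO[Si](c1ccccc1)(c1ccccc1)C(C)(C)C | intermediate
35 | (1R,2S,5R,9S)-2-hydroxy-1-[(3Z)-5-hydroxy-4-methylpent-3-en-1-yl]-9-[(3Z)-5-hydroxy-3-methylpent-3-en-1-yl]-5-methyl-6,8-dioxabicyclo[3.2.2]nonan-7-one (CNP0105745.1) | C/C(=C/CC[C@@]12O[C@@H](CC/C(C)=C\CO)[C@@](C)(CC[C@@H]1O)OC2=O)CO | target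

## Step count and risks

Total steps: 22. Longest linear sequence: 22 steps (1 to 35); all other inputs are purchased.

The three steps most likely to fail:

**Step 4** (Payne rearrangement at a tertiary epoxide carbon with in-flask ylide trapping; the equilibrium may be slow). The fallback sets out from 4 and comes back at 6. Compound 4 is treated with PhNCO and pyridine to give the N-phenylcarbamate F1. BF3·OEt2 in CH2Cl2 at −20 °C then makes the carbamate carbonyl oxygen open the epoxide 5-exo at C7 with inversion, and acidic aqueous work-up hydrolyses the iminocarbonate to the cyclic carbonate F2, leaving the C6 hydroxyl free. K2CO3 in MeOH gives the triol F3. TEMPO with PhI(OAc)2 oxidises only the primary alcohol to the hydroxy aldehyde F4, and Ph3P=CH2 in THF converts it to 6.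

**Step 13** (intermolecular formation of a quaternary α-alkoxy centre; facial control rests on the lithium chelate). The fallback sets out from 19 and comes back at 23, replacing the alkylation by an Ireland–Claisen rearrangement. Ti(OiPr)4-catalysed transesterification of 19 with allyl alcohol gives the allyl ester F5. Et3SiOTf with 2,6-lutidine gives the silyl ether F6. KN(SiMe3)2 and Me3SiCl in THF at −78 °C form the silyl ketene acetal, which on warming shifts the allyl group [3,3] to C11 on the face anti to the C10 silyloxy group, giving after aqueous work-up the acid F7. Me3SiCHN2 in MeOH/toluene then gives 23.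

**Step 21** (the bridged lactol may be too sparsely populated for the oxidation to run through to the lactone). The fallback sets out from 31 and comes back at 34, using acyl activation instead of lactol oxidation. TEMPO (cat.) with PhI(OAc)2 in MeCN/H2O oxidises the primary alcohol to the hydroxy acid F8. Yamaguchi lactonisation (2,4,6-trichlorobenzoyl chloride, Et3N, then DMAP in toluene) closes the six-membered lactone onto the tertiary C7 hydroxyl to give 34.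

## Further compounds

F1 | step 4 | [(2S,3S)-3-[(3Z)-5-(TBDPS-oxy)-3-methylpent-3-en-1-yl]-2-methyloxiran-2-yl]methyl N-phenylcarbamate | O=C(Nc1ccccc1)OC[C@]1(C)O[C@H]1CC/C(C)=C\CO[Si](c1ccccc1)(c1ccccc1)C(C)(C)C
F2 | step 4 | (4R)-4-[(1S,4Z)-6-(TBDPS-oxy)-1-hydroxy-4-methylhex-4-en-1-yl]-4-methyl-1,3-dioxolan-2-one | C[C@@]1(COC(=O)O1)[C@@H](O)CC/C(C)=C\CO[Si](c1ccccc1)(c1ccccc1)C(C)(C)C
F3 | step 4 | (2R,3S,6Z)-8-(TBDPS-oxy)-2,6-dimethyloct-6-ene-1,2,3-triol | C[C@@](O)(CO)[C@@H](O)CC/C(C)=C\CO[Si](c1ccccc1)(c1ccccc1)C(C)(C)C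
F4 | step 4 | (2S,3S,6Z)-8-(TBDPS-oxy)-2,3-dihydroxy-2,6-dimethyloct-6-enal | C[C@@](O)(C=O)[C@@H](O)CC/C(C)=C\CO[Si](c1ccccc1)(c1ccccc1)C(C)(C)C
F5 | step 13 | prop-2-en-1-yl (2R,3S,6R,7S)-7-[(3Z)-5-(TBDPS-oxy)-3-methylpent-3-en-1-yl]-3-hydroxy-6-(PMB-oxy)-6-methyloxepane-2-carboxylate | C=CCOC(=O)[C@@H]1O[C@@H](CC/C(C)=C\CO[Si](c2ccccc2)(c2ccccc2)C(C)(C)C)[C@](C)(OCc2ccc(OC)cc2)CC[C@@H]1O
F6 | step 13 | prop-2-en-1-yl (2R,3S,6R,7S)-7-[(3Z)-5-(TBDPS-oxy)-3-methylpent-3-en-1-yl]-6-(PMB-oxy)-6-methyl-3-(TES-oxy)oxepane-2-carboxylate | C=CCOC(=O)[C@@H]1O[C@@H](CC/C(C)=C\CO[Si](c2ccccc2)(c2ccccc2)C(C)(C)C)[C@](C)(OCc2ccc(OC)cc2)CC[C@@H]1O[Si](CC)(CC)CC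
F7 | step 13 | (2R,3S,6R,7S)-7-[(3Z)-5-(TBDPS-oxy)-3-methylpent-3-en-1-yl]-6-(PMB-oxy)-6-methyl-2-(prop-2-en-1-yl)-3-(TES-oxy)oxepane-2-carboxylic acid | OC(=O)[C@]1(CC=C)O[C@@H](CC/C(C)=C\CO[Si](c2ccccc2)(c2ccccc2)C(C)(C)C)[C@](C)(OCc2ccc(OC)cc2)CC[C@@H]1O[Si](CC)(CC)CC
F8 | step 21 | (2R,3S,6R,7S)-2-[(3Z)-5-(TBDPS-oxy)-4-methylpent-3-en-1-yl]-7-[(3Z)-5-(TBDPS-oxy)-3-methylpent-3-en-1-yl]-6-hydroxy-6-methyl-3-(TES-oxy)oxepane-2-carboxylic acid | OC(=O)[C@]1(CC/C=C(/C)CO[Si](c2ccccc2)(c2ccccc2)C(C)(C)C)O[C@@H](CC/C(C)=C\CO[Si](c2ccccc2)(c2ccccc2)C(C)(C)C)[C@](C)(O)CC[C@@H]1O[Si](CC)(CC)CC
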